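All runs are calculated for substances that don't exist, noise included.

in all of them: electrophile 10 mM; gas 0.33 mM (held)
- Monday's: nucleophile 38 mM; run made earlier
- Sunday's: nucleophile 72 mM; run made earlier
- east: nucleophile 39.0 mM; time 6.0 min
- north-east: nucleophile 51.0 mM; time 6.0 min
- south-west: nucleophile 30.0 mM; time 6.0 min

| run | time / min | electrophile / % | target / % |
|---|---|---|---|
| Monday's | 0.417 | 88.0 | 10.8 |
| Monday's | 0.833 | 79.2 | 21.3 |
| Monday's | 1.33 | 69.4 | 30.5 |
| Monday's | 1.50 | 66.8 | 33.6 |
| Monday's | 2.00 | 58.8 | 40.3 |
| Monday's | 2.50 | 51.8 | 47.7 |
| Monday's | 3.00 | 46.3 | 53.8 |
| Sunday's | 0.167 | 92.0 | 8.8 |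
| Sunday's | 0.500 | 76.3 | 23.8 |
| Sunday's | 0.833 | 64.7 | 35.9 |
| Sunday's | 1.33 | 51.0 | 49.7 |
| Sunday's | 2.00 | 36.4 | 63.5 |
| Sunday's | 2.50 | 30.1 | 72.1 |
| Sunday's | 3.00 | 23.6 | 76.9 |

(readings scatter by 0.5 percentage points)

1. part of the electrophile that has reacted at the end, east
2. part of the electrophile that has reacted at the end, north-east
3. part of the electrophile that has reacted at the end, south-west
4. what raising the concentration of nucleophile from its lowest to its highest value here does to the part of the electrophile that has reacted (changes below 5 percentage points count as none) (it rises / it falls / no change)

- at the start none of free base is dissolved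
- the numbers in the tables scatter by 0.5 percentage points (one standard deviation)
- candidate steps: acid set free + free base <-> salt of the base; gas <-> free base; free base <-> dormant form; nucleophile + acid set free <-> protonated nucleophile; electrophile + nucleophile -> acid set free + target

I started from the rate constant of the main step, in which electrophile and nucleophile give target and acid set free. In Monday's run the electrophile fell to 79.2% by 0.833 min, a pseudo-first-order constant of 0.280 min⁻¹; in Sunday's run it fell to 76.3% by 0.500 min, a constant of 0.541 min⁻¹. Those constants stand in the ratio 1.93 and the charges of nucleophile in the ratio 1.89, so I took the rate as first order in each partner.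

The quantity I carried was the half-life of electrophile at the charged nucleophile, which is ln(2) over the Sunday constant scaled to the charge. For south-west it came to 3.07 min.

Taking the main step by itself, with nucleophile held at its charge, I reckoned 74.2% for south-west by 6.0 min. The main step itself spends one nucleophile per electrophile, and that brought my figure down to 68.7%. If every acid set free then took a further nucleophile, the figure fell to 63.1%.

Free base from the gas offers each acid a second road, one that costs no nucleophile. I followed one acid to this fork and, as a guess of my own, gave it a chance of 0.5 of landing on nucleophile. That reckoning gave 65.9% for south-west, 76.0% for east and 85.2% for north-east, a rise of 19 percentage points across the range.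

The forecast stood higher than my figures, at 68%, 77% and 86% for the same flasks, with the trend it rises; it held that “the dissolved base mops up much of the acid, not all of it”.

The flasks gave 66.0% for south-west, 75.9% for east and 85.1% for north-east, and the trend was it rises, by 19 points.

    acid set free + free base ⇌ salt of the base, settled at all times (K = 3.20 × 10⁵ M⁻¹)
    gas ⇌ free base, rate k2*(csat - [free base]) (kL = 1.50 s⁻¹)
    free base ⇌ dormant form (K = 770, k = 0.00150 s⁻¹)
    nucleophile + acid set free ⇌ protonated nucleophile, settled at all times (K = 11000 M⁻¹)
    electrophile + nucleophile → acid set free + target (k = 0.130 M⁻¹ s⁻¹)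

At 1.91 min in south-west, the main step gave a half-life of 3.7 min for electrophile against 13 min for nucleophile, and at the end south-west held 34% of its electrophile and 63% of its nucleophile unbound. Scaled to a neighbour of south-west charged with 7.5 mM of nucleophile, my half-life became 12.3 min, which reckons to 28.7% at constant nucleophile by 6.00 min, and that flask gave 23.4%.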